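**Retrosynthetic overview**
1. Target 41 ← C9 acylation with (R)-2-methylglycidate ← C8 acetate ← C4=C5 epoxidation, lactone α-methylenation and C14 oxidation, all on a cis-fused 6,12-lactone of a cyclodeca-1(10),4-diene that carries O8 and O9 as two different benzyl-type ethers.
2. Ten-membered ring ← anionic oxy-Cope ring expansion of a 1,6-dialkenyl-3-methylcyclohex-2-en-1-ol: the temporary ring bond C1–C6 (absent from the target) breaks while C8–C9 forms between two enol-ether termini, and the enolate is alkylated at C7 with methyl bromoacetate.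
3. Enabling feature: C6 bears oxygen and C1=C10 is an olefin, so C6(O)–C7–C8–C9–C10=C1 is an oxy-Cope retron centred on C8–C9. The cis C4–C5 unit (the later cis-epoxide) with C2 and C3 fits into a cyclohexene made of C1–C6, and O8 and O9 are the enol-ether oxygens.
4. Cope substrate ← (S)-keto ester 7 (SAMP-hydrazone alkylation of 3-methylcyclohexenone) + a (Z)-2-alkoxyvinyllithium. A temporary cis-fused γ-lactone O6–C14 is used to build the C9 enol ether and is then opened by reduction. The C1 and C6 stereocentres are relayed through the chair to C8/C9 and disappear.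
5. Ring order: cyclohexene (bought) → temporary γ-lactone → ten-membered carbocycle (six-ring opened) → 6,12-γ-lactone → epoxide.

Key step: step 9

**Remarks on the chemistry**
- The target SMILES is read as drawn: cis-fused lactone (H6/H7 cis), cis-4,5-epoxide (C3 and C6 cis), ring-cis C1=C10, 8,9-threo; the route is built for this isomer.
- Locants follow the germacrane skeleton: ring C1–C10; lactone C11–C13 (C12 carbonyl, C13 methylene); C14 on C10; C15 methyl on C4. In the six-ring intermediates the ring is C1–C6.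
- DMB = 3,4-dimethoxybenzyl, PMB = 4-methoxybenzyl, TBS = tert-butyldimethylsilyl.
- Compound 9 is the commercial cis/trans mixture. The C=N geometry of the hydrazones is not defined.
- Compounds 15–19 are acid-sensitive (tertiary allylic C–O next to an enol ether) and should be handled on Et3N-deactivated silica.

**Route**

Step 1
Reactants: 1 3-methylcyclohex-2-en-1-one; 2 (S)-1-amino-2-(methoxymethyl)pyrrolidine (SAMP)
Product: 3 SAMP hydrazone of 3-methylcyclohex-2-en-1-one
Conditions: p-TsOH (cat.), cyclohexane, reflux, Dean–Stark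
Reagents that add atoms: none
Why: Acid-catalysed hydrazone formation with azeotropic removal of water, the β,β-disubstituted enone being too hindered for competing aza-Michael addition.

Step 2
Reactants: 3 SAMP hydrazone of 3-methylcyclohex-2-en-1-one; 4 methyl bromoacetate
Product: 6 SAMP hydrazone of methyl 2-[(1S)-4-methyl-2-oxocyclohex-3-en-1-yl]acetate, via lithium azaenolate 5 (not isolated)
Conditions: LiN(i-Pr)2, THF, −78 °C; then 4, −100 → −78 °C
Reagents that add atoms: none
Why: Kinetic deprotonation at the ring CH2 next to C=N gives the cross-conjugated lithium azaenolate, which is alkylated on the face left open by the chelated methoxymethyl group (SAMP-hydrazone alkylation), setting C1 as S.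

Step 3
Reactants: 6 SAMP hydrazone of methyl 2-[(1S)-4-methyl-2-oxocyclohex-3-en-1-yl]acetate
Product: 7 methyl 2-[(1S)-4-methyl-2-oxocyclohex-3-en-1-yl]acetate
Conditions: saturated aqueous oxalic acid, Et2O, 20 °C
Reagents that add atoms: water, O
Why: Mild two-phase hydrazone hydrolysis frees the ketone without epimerising the α-centre and returns the auxiliary.

Step 4
Reactants: 8 3,4-dimethoxybenzyl alcohol; 9 1,2-dibromoethene
Product: 12 (Z)-1-bromo-2-(3,4-dimethoxybenzyloxy)ethene, via sodium 3,4-dimethoxybenzyl oxide 10 (not isolated), via bromoethyne 11 (not isolated)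
Conditions: NaH (1.2 equiv), THF, 0 → 20 °C
Reagents that add atoms: none
Why: Base-induced loss of HBr gives bromoethyne, to which the alkoxide adds in anti fashion (nucleophilic addition to a haloalkyne), so the (Z)-2-bromovinyl ether should result.

Step 5
Reactants: 7 methyl 2-[(1S)-4-methyl-2-oxocyclohex-3-en-1-yl]acetate; 12 (Z)-1-bromo-2-(3,4-dimethoxybenzyloxy)ethene
Product: 15 cis-fused lactone (3aS,7aR)-7a-[(Z)-2-(3,4-dimethoxybenzyloxy)ethenyl]-6-methyl-3a,4,5,7a-tetrahydro-1-benzofuran-2(3H)-one, via alkenyllithium 13 (not isolated), via lithium alkoxide 14 (not isolated)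
Conditions: 12, t-BuLi (2 equiv), Et2O, −78 °C; then 7, THF, −78 → 0 °C
Reagents that add atoms: none
Why: Bromine–lithium exchange with retention gives the (Z)-alkenyllithium, which adds 1,2 to the ketone on the face opposite the C1 acetate arm (equatorial attack, as for alkenyl metals on 6-substituted cyclohexenones), and the alkoxide, now cis to that arm, closes the cis-fused γ-lactone, which sets C6.

Step 6
Reactants: 15 cis-fused lactone (3aS,7aR)-7a-[(Z)-2-(3,4-dimethoxybenzyloxy)ethenyl]-6-methyl-3a,4,5,7a-tetrahydro-1-benzofuran-2(3H)-one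
Product: 17 (3E,3aS,7aS)-7a-[(Z)-2-(3,4-dimethoxybenzyloxy)ethenyl]-3-[(4-methoxybenzyloxy)methylidene]-6-methyl-3a,4,5,7a-tetrahydro-1-benzofuran-2(3H)-one, via sodium enolate 16 (not isolated)
Conditions: NaH, HCO2Me, THF, 0 → 20 °C; then 4-MeOC6H4CH2Cl, NaI (cat.), DMF, 20 °C
Reagents that add atoms: methyl formate, COC=O; 4-methoxybenzyl chloride, COc1ccc(CCl)cc1
Why: Claisen formylation of the lactone enolate followed by O-alkylation of the sodium hydroxymethylene enolate in DMF, which for 2-formyl lactones and esters gives the (E)-alkoxymethylene isomer (ether oxygen anti to the carbonyl, hence cis to C1).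

Step 7
Reactants: 17 (3E,3aS,7aS)-7a-[(Z)-2-(3,4-dimethoxybenzyloxy)ethenyl]-3-[(4-methoxybenzyloxy)methylidene]-6-methyl-3a,4,5,7a-tetrahydro-1-benzofuran-2(3H)-one
Product: 18 (1S,6S)-1-[(Z)-2-(3,4-dimethoxybenzyloxy)ethenyl]-6-[(E)-3-hydroxy-1-(4-methoxybenzyloxy)prop-1-en-2-yl]-3-methylcyclohex-2-en-1-ol
Conditions: (i-Bu)2AlH (3.5 equiv), CH2Cl2, −78 → 0 °C; Rochelle salt
Reagents that add atoms: none
Why: Hydride reduction of the vinylogous carbonate lactone takes place 1,2 at the carbonyl (through the lactol and the β-alkoxy enal) and opens the temporary ring to the diol, leaving both enol ethers and their geometries untouched.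

Step 8
Reactants: 18 (1S,6S)-1-[(Z)-2-(3,4-dimethoxybenzyloxy)ethenyl]-6-[(E)-3-hydroxy-1-(4-methoxybenzyloxy)prop-1-en-2-yl]-3-methylcyclohex-2-en-1-ol
Product: 19 (1S,6S)-6-[(E)-3-(tert-butyldimethylsilyloxy)-1-(4-methoxybenzyloxy)prop-1-en-2-yl]-1-[(Z)-2-(3,4-dimethoxybenzyloxy)ethenyl]-3-methylcyclohex-2-en-1-ol
Conditions: TBSCl, imidazole, DMF, 0 °C
Reagents that add atoms: tert-butyl(chloro)dimethylsilane, CC(C)(C)[Si](C)(C)Cl
Why: Selective silylation of the primary allylic hydroxyl, the hindered tertiary alcohol being left free for the alkoxide-triggered rearrangement.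

Step 9
Reactants: 19 (1S,6S)-6-[(E)-3-(tert-butyldimethylsilyloxy)-1-(4-methoxybenzyloxy)prop-1-en-2-yl]-1-[(Z)-2-(3,4-dimethoxybenzyloxy)ethenyl]-3-methylcyclohex-2-en-1-ol; 4 methyl bromoacetate
Product: 22 ten-membered keto ester (C6 ketone; 7R CH2CO2Me; 8S O-DMB; 9S O-PMB; 14-OTBS; C1=C10 ring-trans; C4=C5 ring-cis), via potassium alkoxide 20 (not isolated), via potassium dienolate 21 (not isolated)
Conditions: KN(SiMe3)2, THF, 0 → 35 °C (no crown ether); then −78 °C, 4, −78 → −40 °C; NH4Cl
Reagents that add atoms: none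
Why: Deprotonation gives the potassium alkoxide 20, whose C1–C6 bond breaks while C8–C9 forms in a concerted [3,3] shift through a chair that has both ring bonds (C1–C2, C6–C5) equatorial and both ether oxygens axial, O8 held next to the alkoxide oxygen by the potassium ion, and the cross-conjugated dienolate 21 is then C-alkylated at C7. The closest known reaction type is the anionic oxy-Cope ring expansion of 1,6-dialkenylcyclohex-2-enols to cyclodeca-2,6-dienones with trapping of the enolate by an alkyl halide. The ten-membered ring is closed by enlarging the cyclohexene with the four alkenyl carbons, the new bond joining the two enol-ether termini suprafacially in a six-centre transition state. C8 and C9 (both S, threo) follow from the Z and E geometries of the two enol ethers together with the C1 and C6 configurations read through the chair, and C7 (R) follows from alkylation of the ring-trans enolate on its peripheral face, anti to the new C8–C9 bond. The step needs chair over boat (secured by the trans-diequatorial ring bonds), C- over O-alkylation (soft bromoacetate) and no β-loss of the C8 alkoxide from the enolate (the potassium-bridged C8–O bond lies in the enolate plane, orthogonal to the π system, and the enolate is trapped at −78 °C).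

Step 10
Reactants: 22 ten-membered keto ester (C6 ketone; 7R CH2CO2Me; 8S O-DMB; 9S O-PMB; 14-OTBS; C1=C10 ring-trans; C4=C5 ring-cis)
Product: 24 cis-fused 6,12-lactone (H6/H7 cis; 8-O-DMB; 9-O-PMB; 14-OTBS; C1=C10 ring-trans), via allylic alcohol 23 (not isolated)
Conditions: NaBH4, CeCl3·7H2O, MeOH/THF, −78 → −40 °C; then 20 °C
Reagents that add atoms: none
Why: Luche 1,2-reduction of the enone with hydride delivered anti to the C8 ring branch (Felkin–Anh, ring periphery) should place O6 cis to the C7 acetate arm, and the alkoxide then closes the cis-fused γ-lactone by acyl substitution, which sets C6.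

Step 11
Reactants: 24 cis-fused 6,12-lactone (H6/H7 cis; 8-O-DMB; 9-O-PMB; 14-OTBS; C1=C10 ring-trans)
Product: 25 C14 allylic alcohol of the cis-fused 6,12-lactone (C1=C10 ring-trans)
Conditions: Bu4NF, THF, 0 °C
Reagents that add atoms: none
Why: Fluoride cleavage of the primary silyl ether, the only silyl group present.

Step 12
Reactants: 25 C14 allylic alcohol of the cis-fused 6,12-lactone (C1=C10 ring-trans)
Product: 27 ring-cis C14 enal of the cis-fused 6,12-lactone, via ring-trans enal 26 (not isolated)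
Conditions: MnO2, CH2Cl2, 20 °C; filter; I2 (5 mol %), CH2Cl2, daylight, 20 °C; Na2S2O3
Reagents that add atoms: none
Why: MnO2 oxidises the only allylic alcohol to the enal, and reversible addition of iodine atoms to the strained ring-trans trisubstituted enal should equilibrate C1=C10 to the less strained ring-cis isomer (thermodynamic olefin isomerisation), which is the geometry of the target.

Step 13
Reactants: 27 ring-cis C14 enal of the cis-fused 6,12-lactone
Product: 29 ring-cis C14 methyl ester of the cis-fused 6,12-lactone, via carboxylic acid 28 (not isolated)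
Conditions: NaClO2, NaH2PO4, 2-methyl-2-butene, t-BuOH/H2O, 0 °C; then Me3SiCHN2, PhMe/MeOH, 0 °C
Reagents that add atoms: sodium chlorite, [Na+].[O-]Cl=O; (trimethylsilyl)diazomethane, C[Si](C)(C)C=[N+]=[N-]
Why: Pinnick oxidation converts the enal into the acid without touching the olefins or the olefin geometry, and the acid is methylated with (trimethylsilyl)diazomethane.

Step 14
Reactants: 29 ring-cis C14 methyl ester of the cis-fused 6,12-lactone
Product: 33 α-methylene lactone (8-O-DMB; 9-O-PMB; C4=C5 olefin), via lithium enolate 30 (not isolated), via Mannich base 31 (not isolated), via ammonium iodide 32 (not isolated)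
Conditions: LiN(SiMe3)2, THF, −78 °C; CH2=NMe2+ I−, −78 → 0 °C; MeI, MeOH, 20 °C; NaHCO3 (aq), CH2Cl2
Reagents that add atoms: N,N-dimethylmethyleneiminium iodide (Eschenmoser's salt), C=[N+](C)C.[I-]
Why: Mannich reaction of the lactone enolate with Eschenmoser's salt, quaternisation and Hofmann-type elimination give the α-methylene lactone, the lactone CH2 being deprotonated faster than the C2 hydrogens of the enoate, which lie trans to the ester carbonyl.

Step 15
Reactants: 33 α-methylene lactone (8-O-DMB; 9-O-PMB; C4=C5 olefin)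
Product: 34 4,5-epoxide (4R,5S; cis; 8-O-DMB; 9-O-PMB)
Conditions: mCPBA, NaHCO3, CH2Cl2, 0 °C
Reagents that add atoms: 3-chloroperoxybenzoic acid, OOC(=O)c1cccc(Cl)c1
Why: Prilezhaev epoxidation of the only electron-rich olefin, where A(1,3) strain keeps H6 in the olefin plane so that the peracid should attack the peripheral face syn to the lactone oxygen and anti to C7, giving the cis-epoxide threo to O6.

Step 16
Reactants: 34 4,5-epoxide (4R,5S; cis; 8-O-DMB; 9-O-PMB)
Product: 35 C8 alcohol (9-O-PMB retained)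
Conditions: DDQ (1.2 equiv), CH2Cl2/pH 7 buffer, 0 °C
Reagents that add atoms: none
Why: Oxidative cleavage of the more electron-rich 3,4-dimethoxybenzyl ether by DDQ, which is selective over a 4-methoxybenzyl ether at 0 °C, and the buffer protects the epoxide.

Step 17
Reactants: 35 C8 alcohol (9-O-PMB retained)
Product: 36 C8 acetate (9-O-PMB)
Conditions: Ac2O, pyridine, DMAP (cat.), CH2Cl2, 0 °C
Reagents that add atoms: acetic anhydride, CC(=O)OC(C)=O
Why: DMAP-catalysed acetylation of the secondary alcohol while O9 is still an ether, so that no acyl migration is possible.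

Step 18
Reactants: 36 C8 acetate (9-O-PMB)
Product: 37 C9 alcohol (8-acetate)
Conditions: DDQ (2 equiv), CH2Cl2/pH 7 buffer, 20 °C
Reagents that add atoms: none
Why: DDQ oxidation of the 4-methoxybenzyl ether frees the C9 hydroxyl under neutral buffered conditions that should leave the epoxide, the α-methylene lactone and the neighbouring acetate in place.

Step 19
Reactants: 38 methyl (2R)-2-methyloxirane-2-carboxylate
Product: 39 lithium (2R)-2-methyloxirane-2-carboxylate
Conditions: LiOH·H2O (1.0 equiv), THF/H2O, 0 °C; freeze-dry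
Reagents that add atoms: lithium hydroxide, [Li+].[OH-]
Why: Saponification at 0 °C gives the carboxylate without opening the epoxide or touching the quaternary stereocentre.

Step 20
Reactants: 37 C9 alcohol (8-acetate); 39 lithium (2R)-2-methyloxirane-2-carboxylate
Product: 41 target CNP0159450.1, via mixed anhydride 40 (not isolated)
Conditions: 39, 2,4,6-Cl3C6H2COCl, THF, 20 °C; then 37, Et3N, DMAP, PhMe, 20 °C
Reagents that add atoms: none
Why: Yamaguchi esterification through the mixed anhydride acylates the hindered allylic C9 hydroxyl without touching any stereocentre.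

**Compound list**
1 | 3-methylcyclohex-2-en-1-one | CC1=CC(=O)CCC1 | starting material
2 | (S)-1-amino-2-(methoxymethyl)pyrrolidine (SAMP) | COC[C@@H]1CCCN1N | starting material
3 | SAMP hydrazone of 3-methylcyclohex-2-en-1-one (C=N geometry not defined) | CC1=CC(=NN2CCC[C@H]2COC)CCC1 | intermediate
4 | methyl bromoacetate | COC(=O)CBr | starting material
5 | lithium azaenolate of 3 (deprotonated at the ring CH2 next to C=N) | CC1=CC(=CCC1)N([Li])N1CCC[C@H]1COC | intermediate
6 | SAMP hydrazone of methyl 2-[(1S)-4-methyl-2-oxocyclohex-3-en-1-yl]acetate | CC1=CC(=NN2CCC[C@H]2COC)[C@@H](CC1)CC(=O)OC | intermediate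
7 | methyl 2-[(1S)-4-methyl-2-oxocyclohex-3-en-1-yl]acetate | CC1=CC(=O)[C@@H](CC1)CC(=O)OC | intermediate
8 | 3,4-dimethoxybenzyl alcohol | COc1ccc(CO)cc1OC | starting material
9 | 1,2-dibromoethene (cis/trans mixture) | BrC=CBr | starting material
10 | sodium 3,4-dimethoxybenzyl oxide | [Na+].[O-]Cc1ccc(OC)c(OC)c1 | intermediate
11 | bromoethyne | BrC#C | intermediate
12 | (Z)-1-bromo-2-(3,4-dimethoxybenzyloxy)ethene | Br/C=C\OCc1ccc(OC)c(OC)c1 | intermediate
13 | (Z)-2-(3,4-dimethoxybenzyloxy)ethenyllithium | [Li]/C=C\OCc1ccc(OC)c(OC)c1 | intermediate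
14 | lithium alkoxide of the 1,2-adduct of 13 and 7 (alkoxide cis to the CH2CO2Me arm, alkenyl group trans to it) | CC1=C[C@@](O[Li])(/C=C\OCc2ccc(OC)c(OC)c2)[C@@H](CC1)CC(=O)OC | intermediate
15 | (3aS,7aR)-7a-[(Z)-2-(3,4-dimethoxybenzyloxy)ethenyl]-6-methyl-3a,4,5,7a-tetrahydro-1-benzofuran-2(3H)-one (cis-fused) | CC1=C[C@]2(/C=C\OCc3ccc(OC)c(OC)c3)OC(=O)C[C@@H]2CC1 | intermediate
16 | sodium enolate of the 3-formyl derivative of 15 | CC1=C[C@]2(/C=C\OCc3ccc(OC)c(OC)c3)OC(=O)C(=C[O-])[C@@H]2CC1.[Na+] | intermediate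
17 | (3E,3aS,7aS)-7a-[(Z)-2-(3,4-dimethoxybenzyloxy)ethenyl]-3-[(4-methoxybenzyloxy)methylidene]-6-methyl-3a,4,5,7a-tetrahydro-1-benzofuran-2(3H)-one | CC1=C[C@]2(/C=C\OCc3ccc(OC)c(OC)c3)OC(=O)/C(=C/OCc3ccc(OC)cc3)[C@@H]2CC1 | intermediate
18 | (1S,6S)-1-[(Z)-2-(3,4-dimethoxybenzyloxy)ethenyl]-6-[(E)-3-hydroxy-1-(4-methoxybenzyloxy)prop-1-en-2-yl]-3-methylcyclohex-2-en-1-ol | CC1=C[C@@](O)(/C=C\OCc2ccc(OC)c(OC)c2)[C@@H](CC1)/C(CO)=C\OCc1ccc(OC)cc1 | intermediate
19 | (1S,6S)-6-[(E)-3-(tert-butyldimethylsilyloxy)-1-(4-methoxybenzyloxy)prop-1-en-2-yl]-1-[(Z)-2-(3,4-dimethoxybenzyloxy)ethenyl]-3-methylcyclohex-2-en-1-ol | CC1=C[C@@](O)(/C=C\OCc2ccc(OC)c(OC)c2)[C@@H](CC1)/C(CO[Si](C)(C)C(C)(C)C)=C\OCc1ccc(OC)cc1 | intermediate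
20 | potassium alkoxide of 19 | CC1=C[C@@]([O-])(/C=C\OCc2ccc(OC)c(OC)c2)[C@@H](CC1)/C(CO[Si](C)(C)C(C)(C)C)=C\OCc1ccc(OC)cc1.[K+] | intermediate
21 | potassium dienolate of the ten-membered ketone (C6=C7 ring-trans enolate, C1=C10 ring-trans, C4=C5 ring-cis; 8S O-DMB, 9S O-PMB, 14-OTBS) | [K+].[O-]/C1=C\[C@H](OCc2ccc(OC)c(OC)c2)[C@@H](OCc2ccc(OC)cc2)/C(CO[Si](C)(C)C(C)(C)C)=C/CC/C(C)=C\1 | intermediate
22 | ten-membered keto ester: C6 ketone, 7R CH2CO2Me, 8S O-DMB, 9S O-PMB, 14-OTBS, C1=C10 ring-trans, C4=C5 ring-cis | O=C1[C@H](CC(=O)OC)[C@H](OCc2ccc(OC)c(OC)c2)[C@@H](OCc2ccc(OC)cc2)/C(CO[Si](C)(C)C(C)(C)C)=C/CC/C(C)=C\1 | intermediate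
23 | C6 allylic alcohol of 22 (O6 cis to the C7 acetate arm) | O[C@@H]1[C@H](CC(=O)OC)[C@H](OCc2ccc(OC)c(OC)c2)[C@@H](OCc2ccc(OC)cc2)/C(CO[Si](C)(C)C(C)(C)C)=C/CC/C(C)=C\1 | intermediate
24 | cis-fused 6,12-lactone (H6/H7 cis), 8-O-DMB, 9-O-PMB, 14-OTBS, C1=C10 ring-trans, C4=C5 ring-cis | O=C1O[C@@H]2[C@H](C1)[C@H](OCc1ccc(OC)c(OC)c1)[C@@H](OCc1ccc(OC)cc1)/C(CO[Si](C)(C)C(C)(C)C)=C/CC/C(C)=C\2 | intermediate
25 | C14 allylic alcohol of lactone 24 | O=C1O[C@@H]2[C@H](C1)[C@H](OCc1ccc(OC)c(OC)c1)[C@@H](OCc1ccc(OC)cc1)/C(CO)=C/CC/C(C)=C\2 | intermediate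
26 | ring-trans C14 enal | O=C1O[C@@H]2[C@H](C1)[C@H](OCc1ccc(OC)c(OC)c1)[C@@H](OCc1ccc(OC)cc1)/C(C=O)=C/CC/C(C)=C\2 | intermediate
27 | ring-cis C14 enal | O=C1O[C@@H]2[C@H](C1)[C@H](OCc1ccc(OC)c(OC)c1)[C@@H](OCc1ccc(OC)cc1)/C(C=O)=C\CC/C(C)=C\2 | intermediate
28 | ring-cis C14 carboxylic acid | O=C1O[C@@H]2[C@H](C1)[C@H](OCc1ccc(OC)c(OC)c1)[C@@H](OCc1ccc(OC)cc1)/C(C(=O)O)=C\CC/C(C)=C\2 | intermediate
29 | ring-cis C14 methyl ester of the cis-fused 6,12-lactone | O=C1O[C@@H]2[C@H](C1)[C@H](OCc1ccc(OC)c(OC)c1)[C@@H](OCc1ccc(OC)cc1)/C(C(=O)OC)=C\CC/C(C)=C\2 | intermediate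
30 | lithium enolate of lactone 29 | [Li]OC=1O[C@@H]2[C@H](C=1)[C@H](OCc1ccc(OC)c(OC)c1)[C@@H](OCc1ccc(OC)cc1)/C(C(=O)OC)=C\CC/C(C)=C\2 | intermediate
31 | 11-(dimethylaminomethyl) lactone (C11 configuration not defined) | O=C1O[C@@H]2[C@H](C1CN(C)C)[C@H](OCc1ccc(OC)c(OC)c1)[C@@H](OCc1ccc(OC)cc1)/C(C(=O)OC)=C\CC/C(C)=C\2 | intermediate
32 | 11-(trimethylammoniomethyl) lactone iodide | O=C1O[C@@H]2[C@H](C1C[N+](C)(C)C)[C@H](OCc1ccc(OC)c(OC)c1)[C@@H](OCc1ccc(OC)cc1)/C(C(=O)OC)=C\CC/C(C)=C\2.[I-] | intermediate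
33 | α-methylene lactone, 8-O-DMB, 9-O-PMB, C4=C5 olefin | C=C1C(=O)O[C@@H]2[C@H]1[C@H](OCc1ccc(OC)c(OC)c1)[C@@H](OCc1ccc(OC)cc1)/C(C(=O)OC)=C\CC/C(C)=C\2 | intermediate
34 | 4,5-epoxide (4R,5S, cis), 8-O-DMB, 9-O-PMB | C=C1C(=O)O[C@@H]2[C@H]1[C@H](OCc1ccc(OC)c(OC)c1)[C@@H](OCc1ccc(OC)cc1)/C(C(=O)OC)=C\CC[C@@]1(C)O[C@@H]21 | intermediate
35 | C8 alcohol, 9-O-PMB | C=C1C(=O)O[C@@H]2[C@H]1[C@H](O)[C@@H](OCc1ccc(OC)cc1)/C(C(=O)OC)=C\CC[C@@]1(C)O[C@@H]21 | intermediate
36 | C8 acetate, 9-O-PMB | C=C1C(=O)O[C@@H]2[C@H]1[C@H](OC(C)=O)[C@@H](OCc1ccc(OC)cc1)/C(C(=O)OC)=C\CC[C@@]1(C)O[C@@H]21 | intermediate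
37 | C8 acetate, C9 alcohol | C=C1C(=O)O[C@@H]2[C@H]1[C@H](OC(C)=O)[C@@H](O)/C(C(=O)OC)=C\CC[C@@]1(C)O[C@@H]21 | intermediate
38 | methyl (2R)-2-methyloxirane-2-carboxylate | COC(=O)[C@@]1(C)CO1 | starting material
39 | lithium (2R)-2-methyloxirane-2-carboxylate | [Li+].[O-]C(=O)[C@@]1(C)CO1 | intermediate
40 | (2R)-2-methyloxirane-2-carboxylic 2,4,6-trichlorobenzoic anhydride | O=C(OC(=O)[C@@]1(C)CO1)c1c(Cl)cc(Cl)cc1Cl | intermediate
41 | CNP0159450.1 | C=C1C(=O)O[C@@H]2[C@H]1[C@H](OC(C)=O)[C@@H](OC(=O)[C@@]1(C)CO1)/C(C(=O)OC)=C\CC[C@@]1(C)O[C@@H]21 | target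

**Totals and risks**

Total step count: 20 (18 in the main line, one for alkenyl bromide 12, one for carboxylate 39). Longest linear sequence: 18 steps (steps 1–3, 5–18 and 20).

The three steps most likely to fail:

Step 9. The potassium enolate may lose the C8 alkoxide by β-elimination before it is alkylated. A boat pathway may compete and erode the C8/C9 relationship. The enolate may also equilibrate, lowering the facial selectivity at C7. The fallback drops the anionic manifold: alcohol 19 is heated in base-washed toluene at about 190 °C (sealed tube) for a neutral thermal oxy-Cope rearrangement through the same chair (hydroxyl hydrogen-bonded to O8). The enol should tautomerise to the ten-membered ketone lacking the acetate arm F1. This is deprotonated with LiN(i-Pr)2 in THF at −78 °C to its kinetic lithium enolate F2 and alkylated with methyl bromoacetate 4, returning to the route at 22.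

Step 12. The iodine-mediated equilibration may stop short of the ring-cis enal or may be accompanied by iodine addition at C4=C5. The fallback replaces catalytic isomerisation by a stoichiometric addition–elimination. Alcohol 25 is oxidised with MnO2 and the ring-trans enal 26 is isolated. Thiophenol with a trace of Et3N adds to it to give the β-phenylsulfanyl aldehyde F3. NaIO4 oxidises this to the sulfoxide F4, and warming in toluene brings about syn-elimination towards the epimerisable C10–H. This should deliver the less strained ring-cis enal, rejoining the route at 27.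

Step 10. Hydride may be delivered to the other face of the C6 carbonyl, so that the C6 epimer forms and lactonises trans. The fallback accepts that outcome and corrects it by inversion. From 22 under the step 10 conditions, the 6-epi hydroxy ester F5 closes to the trans-fused lactone F6. LiOH in THF/water followed by a pH 4 phosphate buffer opens it to the hydroxy acid F7. Mitsunobu lactonisation (PPh3, diisopropyl azodicarboxylate, THF, 0 °C) closes the γ-lactone with inversion at the allylic C6, giving the cis-fused lactone and returning at 24.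

Further compounds
F1 | step 9 | ten-membered ketone lacking the acetate arm (8S O-DMB, 9S O-PMB, 14-OTBS, C1=C10 ring-trans, C4=C5 ring-cis) | O=C1C[C@H](OCc2ccc(OC)c(OC)c2)[C@@H](OCc2ccc(OC)cc2)/C(CO[Si](C)(C)C(C)(C)C)=C/CC/C(C)=C\1
F2 | step 9 | kinetic lithium enolate of F1 (C6=C7, geometry not defined) | [Li]OC1=C[C@H](OCc2ccc(OC)c(OC)c2)[C@@H](OCc2ccc(OC)cc2)/C(CO[Si](C)(C)C(C)(C)C)=C/CC/C(C)=C\1
F3 | step 12 | β-phenylsulfanyl aldehyde (PhS on C1, CHO on C10, both centres not defined) | O=C1O[C@@H]2[C@H](C1)[C@H](OCc1ccc(OC)c(OC)c1)[C@@H](OCc1ccc(OC)cc1)C(C=O)C(Sc1ccccc1)CC/C(C)=C\2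
F4 | step 12 | sulfoxide of F3 | O=C1O[C@@H]2[C@H](C1)[C@H](OCc1ccc(OC)c(OC)c1)[C@@H](OCc1ccc(OC)cc1)C(C=O)C(S(=O)c1ccccc1)CC/C(C)=C\2
F5 | step 10 | 6-epi hydroxy ester (C6 epimer of 23) | O[C@H]1[C@H](CC(=O)OC)[C@H](OCc2ccc(OC)c(OC)c2)[C@@H](OCc2ccc(OC)cc2)/C(CO[Si](C)(C)C(C)(C)C)=C/CC/C(C)=C\1
F6 | step 10 | trans-fused 6,12-lactone (C6 epimer of 24) | O=C1O[C@H]2[C@H](C1)[C@H](OCc1ccc(OC)c(OC)c1)[C@@H](OCc1ccc(OC)cc1)/C(CO[Si](C)(C)C(C)(C)C)=C/CC/C(C)=C\2
F7 | step 10 | 6-epi hydroxy acid | O[C@H]1[C@H](CC(=O)O)[C@H](OCc2ccc(OC)c(OC)c2)[C@@H](OCc2ccc(OC)cc2)/C(CO[Si](C)(C)C(C)(C)C)=C/CC/C(C)=C\1
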